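## Retrosynthetic overview

1. The target comes from a spirocyclic trienal by aldehyde reduction, acetylation and desilylation. The trienal is made by a Heck union (C16–C17) of a 2-substituted acrolein with a myrcene-type (E)-dienyl iodide, which also fixes the C15=C16 geometry.
2. Cyclopentane (second ring): chelation-controlled intramolecular carbonyl-ene (Prins-type) closure of the C26 aldehyde onto the C14=C15 prenyl olefin, the ring closure assumed in the biogenesis of spiroiridals.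
3. Cyclohexane (first ring): epoxide-initiated cation–olefin cyclisation forming C6–C11. The tetrasubstituted C10=C11 olefin is the nucleophile and an internal carbamate captures the C10 cation, so C6, C11 and C10 are set in one step. The C7 oxygen is then converted into the (Z)-enal.
4. Acyclic precursor: three copper-catalysed carbomagnesiations of propargylic alcohols and two B-alkyl Suzuki couplings. One Sharpless epoxidation supplies all absolute stereochemistry.
5. Ring order: cyclohexane first, spirocyclopentane second.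

Assumption and convention: the target is taken exactly as drawn in the SMILES (CH2OAc trans to C17 on C15=C16); locants C1–C30 are iridal-type (C1 CHO, C3 CH2OH, C6/C10/C11 cyclohexane stereocentres, C14/C26 cyclopentane stereocentres, C28 CH2OAc).

## Route

Step 1
Reactants: 1 5-bromo-2-methylpent-2-ene
Product: 2 (4-methylpent-3-en-1-yl)magnesium bromide
Conditions: Mg turnings, THF, 35–40 °C; titrated and kept as a THF stock solution
Reagents that add atoms: magnesium ([Mg])
Why: Grignard reagent formation by insertion of magnesium into the primary C–Br bond gives a stable homoallylic alkylmagnesium bromide that serves steps 2 and 13.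

Step 2
Reactants: 3 but-2-yn-1-ol; 2 (4-methylpent-3-en-1-yl)magnesium bromide
Product: 6 (2Z)-3-iodo-2-(4-methylpent-3-en-1-yl)but-2-en-1-yl dimethylcarbamate, via alkenylmagnesium chelate 4 (not isolated), via iodomagnesium alkoxide 5 (not isolated)
Conditions: 2 (2.2 equiv), 3, CuI (10 mol%), THF, 0 → 40 °C; I2, −40 → 0 °C; Me2NCOCl, DMAP (cat.), 40 °C
Reagents that add atoms: iodine (II); dimethylcarbamoyl chloride (CN(C)C(Cl)=O)
Why: Copper-catalysed anti-carbomagnesiation of a propargylic alkoxide (Duboudin–Jousseaume) puts the homoprenyl group on the carbon next to CH2O and magnesium on the distal carbon cis to oxygen (chelate 4), so iodinolysis with retention gives the tetrasubstituted Z-olefin (future C9 cis to C26) and the alkoxide is carbamoylated in the same flask.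

Step 3
Reactants: 7 prop-2-yn-1-ol; 8 ethenylmagnesium bromide
Product: 10 (2Z)-2-(iodomethylidene)but-3-en-1-ol, via vinylmagnesium chelate 9 (not isolated)
Conditions: 8 (2.5 equiv), CuI (10 mol%), THF/Et2O, 0 °C → rt; I2, −40 → 0 °C; aq. NH4Cl
Reagents that add atoms: iodine (II)
Why: The same copper-catalysed anti-carbomagnesiation delivers vinyl to the carbon bearing CH2OH and magnesium (then iodine) to the terminal carbon cis to CH2OH, giving the Z-iododiene.

Step 4
Reactants: 10 (2Z)-2-(iodomethylidene)but-3-en-1-ol; 11 tert-butyldimethyl(prop-2-en-1-yloxy)silane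
Product: 13 (2Z)-6-[(tert-butyldimethylsilyl)oxy]-2-ethenylhex-2-en-1-ol, via alkylborane 12 (not isolated)
Conditions: 11, 9-BBN, THF, rt; then 10, Pd(dppf)Cl2 (5 mol%), AsPh3, Cs2CO3, DMF/H2O, rt
Reagents that add atoms: none
Why: B-alkyl Suzuki–Miyaura coupling proceeds with retention at the alkenyl iodide, so the C3–C5 chain ends cis to CH2OH, the geometry that later places this chain equatorial in the cyclisation.

Step 5
Reactants: 13 (2Z)-6-[(tert-butyldimethylsilyl)oxy]-2-ethenylhex-2-en-1-ol; 6 (2Z)-3-iodo-2-(4-methylpent-3-en-1-yl)but-2-en-1-yl dimethylcarbamate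
Product: 15 (2Z,6Z)-10-[(tert-butyldimethylsilyl)oxy]-6-(hydroxymethyl)-3-methyl-2-(4-methylpent-3-en-1-yl)deca-2,6-dien-1-yl dimethylcarbamate, via bis-boryl adduct 14 (not isolated)
Conditions: 13, 9-BBN (2.2 equiv), THF, 0 °C → rt; then 6, Pd(dppf)Cl2 (10 mol%), AsPh3, Cs2CO3, DMF/H2O, 45 °C
Reagents that add atoms: none
Why: 9-BBN hydroborates only the monosubstituted vinyl group (anti-Markovnikov) and the second B-alkyl Suzuki coupling joins C9 to C10 with retention; the allylic carbamate on a tetrasubstituted olefin is a poor substrate for ionisation by zerovalent palladium.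

Step 6
Reactants: 15 (2Z,6Z)-10-[(tert-butyldimethylsilyl)oxy]-6-(hydroxymethyl)-3-methyl-2-(4-methylpent-3-en-1-yl)deca-2,6-dien-1-yl dimethylcarbamate
Product: 16 (2Z)-5-[(2R,3S)-3-{3-[(tert-butyldimethylsilyl)oxy]propyl}-2-(hydroxymethyl)oxiran-2-yl]-3-methyl-2-(4-methylpent-3-en-1-yl)pent-2-en-1-yl dimethylcarbamate
Conditions: Ti(OiPr)4 (20 mol%), D-(−)-diethyl tartrate (24 mol%), t-BuOOH, 4 Å MS, CH2Cl2, −20 °C
Reagents that add atoms: tert-butyl hydroperoxide (CC(C)(C)OO)
Why: Sharpless asymmetric epoxidation oxidises only the olefin of the free allylic alcohol, and D-(−)-tartrate gives the (2R,3S)-epoxide, the sole source of absolute configuration (C6 after inversion).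

Step 7
Reactants: 16 (2Z)-5-[(2R,3S)-3-{3-[(tert-butyldimethylsilyl)oxy]propyl}-2-(hydroxymethyl)oxiran-2-yl]-3-methyl-2-(4-methylpent-3-en-1-yl)pent-2-en-1-yl dimethylcarbamate
Product: 18 (4aS,5S,6S,8aS)-5-{3-[(tert-butyldimethylsilyl)oxy]propyl}-6-hydroxy-6-(hydroxymethyl)-8a-methyl-4a-(4-methylpent-3-en-1-yl)hexahydro-4H-1,3-benzodioxin-2-one, via cyclic iminium salt 17 (not isolated)
Conditions: MeAlCl2 (2.5 equiv), CH2Cl2, −78 °C; aq. potassium sodium tartrate/NaHCO3
Reagents that add atoms: water (O)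
Why: Proposed new method: MeAlCl2 turns the free hydroxyl into an aluminium alkoxide that activates the epoxide and directs opening at the distal carbon C6 (the usual C3 opening of 2,3-epoxy alcohols by organoaluminium reagents; attack at C7 would need a disfavoured 5-endo closure), the tetrasubstituted olefin attacks C6 with inversion through a chair transition state (C5 chain equatorial, C26 axial), and the C10 cation is captured anti by the carbamate carbonyl oxygen to give a six-membered iminium salt that hydrolyses to the cyclic carbonate, so C6, C11 and C10 follow from the epoxide configuration and the olefin geometry; the closest known reactions are Lewis-acid epoxy-olefin (polyene) cyclisations of terpenoid epoxides and carbamate- or carbonate-terminated epoxide-opening cascades.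

Step 8
Reactants: 18 (4aS,5S,6S,8aS)-5-{3-[(tert-butyldimethylsilyl)oxy]propyl}-6-hydroxy-6-(hydroxymethyl)-8a-methyl-4a-(4-methylpent-3-en-1-yl)hexahydro-4H-1,3-benzodioxin-2-one
Product: 19 (4aS,5S,8aS)-5-{3-[(tert-butyldimethylsilyl)oxy]propyl}-8a-methyl-4a-(4-methylpent-3-en-1-yl)tetrahydro-4H-1,3-benzodioxine-2,6(5H)-dione
Conditions: NaIO4, THF/H2O (pH 7), 0 °C → rt
Reagents that add atoms: none
Why: Periodate glycol cleavage removes the hydroxymethyl carbon and gives the C7 ketone under neutral conditions, so the adjacent C6 centre does not epimerise.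

Step 9
Reactants: 19 (4aS,5S,8aS)-5-{3-[(tert-butyldimethylsilyl)oxy]propyl}-8a-methyl-4a-(4-methylpent-3-en-1-yl)tetrahydro-4H-1,3-benzodioxine-2,6(5H)-dione; 20 prop-1-en-2-ylmagnesium bromide
Product: 22 (1R,2S,3S,4S)-2-{3-[(tert-butyldimethylsilyl)oxy]propyl}-3-(hydroxymethyl)-4-methyl-3-(4-methylpent-3-en-1-yl)-1-(prop-1-en-2-yl)cyclohexane-1,4-diol, via magnesium alkoxide carbonate 21 (not isolated)
Conditions: 20 (3 equiv), LaCl3·2LiCl (30 mol%), THF, −78 → 0 °C; then NaOH, MeOH/H2O, rt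
Reagents that add atoms: none
Why: Lanthanum-promoted Grignard 1,2-addition suppresses enolisation (C6 stays intact) and occurs from the equatorial side away from the axial C26 arm (the new C7 centre is lost again in step 10), and saponification of the carbonate in the same flask frees the C10 and C26 hydroxyls.

Step 10
Reactants: 22 (1R,2S,3S,4S)-2-{3-[(tert-butyldimethylsilyl)oxy]propyl}-3-(hydroxymethyl)-4-methyl-3-(4-methylpent-3-en-1-yl)-1-(prop-1-en-2-yl)cyclohexane-1,4-diol
Product: 23 (1R,2S,6R)-6-{3-[(tert-butyldimethylsilyl)oxy]propyl}-2-hydroxy-2-methyl-1-(4-methylpent-3-en-1-yl)-5-[(2Z)-1-oxopropan-2-ylidene]cyclohexane-1-carbaldehyde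
Conditions: IBX (5 equiv), DMSO, 55 °C
Reagents that add atoms: 2-iodoxybenzoic acid (O=C1OI(=O)(O)c2ccccc12)
Why: IBX oxidises the primary C26 alcohol to the aldehyde and effects the Babler–Dauben-type oxidative 1,3-transposition of the tertiary allylic alcohol; in the [3,3] shift the methyl turns toward the less hindered C8 methylene, so the formyl group ends syn to C6 ((Z)-enal, also the isomer with less allylic strain).

Step 11
Reactants: 23 (1R,2S,6R)-6-{3-[(tert-butyldimethylsilyl)oxy]propyl}-2-hydroxy-2-methyl-1-(4-methylpent-3-en-1-yl)-5-[(2Z)-1-oxopropan-2-ylidene]cyclohexane-1-carbaldehyde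
Product: 24 (2Z)-2-[(1S,2S,5S,6S,10R)-10-{3-[(tert-butyldimethylsilyl)oxy]propyl}-1,6-dihydroxy-6-methyl-2-(prop-1-en-2-yl)spiro[4.5]decan-9-ylidene]propanal
Conditions: Me2AlCl (3 equiv), CH2Cl2, −78 → −40 °C
Reagents that add atoms: none
Why: Lewis-acid-promoted intramolecular carbonyl-ene (Prins-type) reaction: aluminium bridges the C10 alkoxide and the C26 carbonyl so the new hydroxyl points to the C10 side (26S), the isopropylidene terminus is expected to approach anti to the aluminated oxygen (trans, 14S), and loss of a methyl proton gives the isopropenyl group.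

Step 12
Reactants: 24 (2Z)-2-[(1S,2S,5S,6S,10R)-10-{3-[(tert-butyldimethylsilyl)oxy]propyl}-1,6-dihydroxy-6-methyl-2-(prop-1-en-2-yl)spiro[4.5]decan-9-ylidene]propanal
Product: 25 2-[(1S,2S,5S,6S,10R)-10-{3-[(tert-butyldimethylsilyl)oxy]propyl}-1,6-dihydroxy-6-methyl-9-[(2Z)-1-oxopropan-2-ylidene]spiro[4.5]decan-2-yl]prop-2-enal
Conditions: SeO2 (1.2 equiv), pyridine (2 equiv), 1,4-dioxane, 70 °C
Reagents that add atoms: selenium dioxide (O=[Se]=O)
Why: Riley-type allylic oxidation (ene then [2,3] shift) attacks the methyl of the electron-rich 1,1-disubstituted olefin and carries it to the aldehyde, while the electron-poor enal olefin and the alcohols are left alone.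

Step 13
Reactants: 7 prop-2-yn-1-ol; 2 (4-methylpent-3-en-1-yl)magnesium bromide
Product: 27 6-methyl-2-methylidenehept-5-en-1-ol, via alkenylmagnesium chelate 26 (not isolated)
Conditions: 2 (2.5 equiv), 7, CuI (10 mol%), THF, 0 °C → rt; aq. NH4Cl
Reagents that add atoms: none
Why: The same copper-catalysed carbomagnesiation of propargyl alcohol adds the homoprenyl group to the internal carbon, and protonolysis gives the 2-substituted allyl alcohol.

Step 14
Reactants: 27 6-methyl-2-methylidenehept-5-en-1-ol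
Product: 28 6-methyl-2-methylidenehept-5-enal
Conditions: MnO2, CH2Cl2, rt
Reagents that add atoms: none
Why: MnO2 oxidises the allylic alcohol selectively to the enal without touching the trisubstituted olefin.

Step 15
Reactants: 28 6-methyl-2-methylidenehept-5-enal; 29 triiodomethane
Product: 31 (1E)-1-iodo-7-methyl-3-methylideneocta-1,6-diene, via iodomethylidene dichromium reagent 30 (not isolated)
Conditions: CrCl2 (6 equiv), THF, 0 °C
Reagents that add atoms: none
Why: Takai olefination converts the aldehyde into the (E)-iodoalkene through the geminal dichromium species.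

Step 16
Reactants: 25 2-[(1S,2S,5S,6S,10R)-10-{3-[(tert-butyldimethylsilyl)oxy]propyl}-1,6-dihydroxy-6-methyl-9-[(2Z)-1-oxopropan-2-ylidene]spiro[4.5]decan-2-yl]prop-2-enal; 31 (1E)-1-iodo-7-methyl-3-methylideneocta-1,6-diene
Product: 32 (2E,4E)-2-[(1S,2S,5S,6S,10R)-10-{3-[(tert-butyldimethylsilyl)oxy]propyl}-1,6-dihydroxy-6-methyl-9-[(2Z)-1-oxopropan-2-ylidene]spiro[4.5]decan-2-yl]-10-methyl-6-methylideneundeca-2,4,9-trienal
Conditions: Pd(OAc)2 (10 mol%), Bu4NCl, NaHCO3, DMF, 40 °C, dark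
Reagents that add atoms: none
Why: Mizoroki–Heck coupling (Jeffery conditions): the dienylpalladium adds to the terminal CH2 of the 2-substituted acrolein and syn β-hydride elimination gives the conjugated (E)-enal with C17 trans to the formyl carbon, which is the C15=C16 geometry of the target; the tetrasubstituted enal cannot act as a Heck acceptor.

Step 17
Reactants: 32 (2E,4E)-2-[(1S,2S,5S,6S,10R)-10-{3-[(tert-butyldimethylsilyl)oxy]propyl}-1,6-dihydroxy-6-methyl-9-[(2Z)-1-oxopropan-2-ylidene]spiro[4.5]decan-2-yl]-10-methyl-6-methylideneundeca-2,4,9-trienal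
Product: 33 (2Z)-2-[(1S,2S,5S,6S,10R)-10-{3-[(tert-butyldimethylsilyl)oxy]propyl}-1,6-dihydroxy-2-[(2E,4E)-1-hydroxy-10-methyl-6-methylideneundeca-2,4,9-trien-2-yl]-6-methylspiro[4.5]decan-9-ylidene]propanal
Conditions: NaBH(OAc)3, AcOH, MeCN, −20 °C
Reagents that add atoms: none
Why: Hydroxyl-directed triacetoxyborohydride 1,2-reduction: the C26 hydroxyl binds boron and delivers hydride to the nearby C28 aldehyde, while the remote, hindered tetrasubstituted C1 enal should react much more slowly.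

Step 18
Reactants: 33 (2Z)-2-[(1S,2S,5S,6S,10R)-10-{3-[(tert-butyldimethylsilyl)oxy]propyl}-1,6-dihydroxy-2-[(2E,4E)-1-hydroxy-10-methyl-6-methylideneundeca-2,4,9-trien-2-yl]-6-methylspiro[4.5]decan-9-ylidene]propanal
Product: 34 (2E,4E)-2-[(1S,2S,5S,6S,10R)-10-{3-[(tert-butyldimethylsilyl)oxy]propyl}-1,6-dihydroxy-6-methyl-9-[(2Z)-1-oxopropan-2-ylidene]spiro[4.5]decan-2-yl]-10-methyl-6-methylideneundeca-2,4,9-trien-1-yl acetate
Conditions: AcCl (1.1 equiv), 2,4,6-collidine, CH2Cl2, −78 °C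
Reagents that add atoms: acetyl chloride (CC(Cl)=O)
Why: Low-temperature acylation with acetyl chloride and collidine is selective for the primary allylic alcohol over the neopentyl secondary C26 and tertiary C10 hydroxyls.

Step 19
Reactants: 34 (2E,4E)-2-[(1S,2S,5S,6S,10R)-10-{3-[(tert-butyldimethylsilyl)oxy]propyl}-1,6-dihydroxy-6-methyl-9-[(2Z)-1-oxopropan-2-ylidene]spiro[4.5]decan-2-yl]-10-methyl-6-methylideneundeca-2,4,9-trien-1-yl acetate
Product: 35 (2E,4E)-2-[(1S,2S,5S,6S,10R)-1,6-dihydroxy-10-(3-hydroxypropyl)-6-methyl-9-[(2Z)-1-oxopropan-2-ylidene]spiro[4.5]decan-2-yl]-10-methyl-6-methylideneundeca-2,4,9-trien-1-yl acetate (target)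
Conditions: HF·pyridine, pyridine, THF, 0 °C
Reagents that add atoms: none
Why: Buffered fluoride desilylation frees the C3 hydroxyl without touching the allylic acetate, the enal or the triene.

## Compound list

1 | 5-bromo-2-methylpent-2-ene | CC(C)=CCCBr | starting material
2 | (4-methylpent-3-en-1-yl)magnesium bromide | CC(C)=CCC[Mg]Br | intermediate
3 | but-2-yn-1-ol | CC#CCO | starting material
4 | 3-methyl-4-(4-methylpent-3-en-1-yl)-2,5-dihydro-1,2-oxamagnesole (cyclic alkenylmagnesium alkoxide) | CC1=C(CCC=C(C)C)CO[Mg]1 | intermediate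
5 | iodomagnesium (2Z)-3-iodo-2-(4-methylpent-3-en-1-yl)but-2-en-1-olate | I[Mg]OC/C(CCC=C(C)C)=C(/C)I | intermediate
6 | (2Z)-3-iodo-2-(4-methylpent-3-en-1-yl)but-2-en-1-yl dimethylcarbamate | CN(C)C(=O)OC/C(CCC=C(C)C)=C(/C)I | intermediate
7 | prop-2-yn-1-ol | C#CCO | starting material
8 | ethenylmagnesium bromide | C=C[Mg]Br | starting material
9 | 4-ethenyl-2,5-dihydro-1,2-oxamagnesole | C=CC1=C[Mg]OC1 | intermediate
10 | (2Z)-2-(iodomethylidene)but-3-en-1-ol | OC/C(C=C)=C\I | intermediate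
11 | tert-butyldimethyl(prop-2-en-1-yloxy)silane | C=CCO[Si](C)(C)C(C)(C)C | starting material
12 | 9-{3-[(tert-butyldimethylsilyl)oxy]propyl}-9-borabicyclo[3.3.1]nonane | CC(C)(C)[Si](C)(C)OCCCB1C2CCCC1CCC2 | intermediate
13 | (2Z)-6-[(tert-butyldimethylsilyl)oxy]-2-ethenylhex-2-en-1-ol | OC/C(C=C)=C\CCCO[Si](C)(C)C(C)(C)C | intermediate
14 | bis(9-BBN) adduct of 13 (9-BBN borinate on oxygen, 9-BBN on the terminal carbon of the former vinyl group, Z-olefin kept) | CC(C)(C)[Si](C)(C)OCCC/C=C(\COB1C2CCCC1CCC2)CCB3C4CCCC3CCC4 | intermediate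
15 | (2Z,6Z)-10-[(tert-butyldimethylsilyl)oxy]-6-(hydroxymethyl)-3-methyl-2-(4-methylpent-3-en-1-yl)deca-2,6-dien-1-yl dimethylcarbamate | OC/C(CC/C(C)=C(\COC(=O)N(C)C)CCC=C(C)C)=C\CCCO[Si](C)(C)C(C)(C)C | intermediate
16 | (2Z)-5-[(2R,3S)-3-{3-[(tert-butyldimethylsilyl)oxy]propyl}-2-(hydroxymethyl)oxiran-2-yl]-3-methyl-2-(4-methylpent-3-en-1-yl)pent-2-en-1-yl dimethylcarbamate | OC[C@@]1(CC/C(C)=C(\COC(=O)N(C)C)CCC=C(C)C)O[C@H]1CCCO[Si](C)(C)C(C)(C)C | intermediate
17 | N-[(4aS,5S,6S,8aS)-5-{3-[(tert-butyldimethylsilyl)oxy]propyl}-6-hydroxy-6-(hydroxymethyl)-8a-methyl-4a-(4-methylpent-3-en-1-yl)hexahydro-4H-1,3-benzodioxin-2-ylidene]-N-methylmethanaminium chloride (aluminium-bound in the flask) | CC(C)=CCC[C@]2([C@H](CCCO[Si](C)(C)C(C)(C)C)[C@](O)(CO)CC[C@]2(C)O3)COC3=[N+](C)C.[Cl-] | intermediate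
18 | (4aS,5S,6S,8aS)-5-{3-[(tert-butyldimethylsilyl)oxy]propyl}-6-hydroxy-6-(hydroxymethyl)-8a-methyl-4a-(4-methylpent-3-en-1-yl)hexahydro-4H-1,3-benzodioxin-2-one | CC(C)=CCC[C@]2([C@H](CCCO[Si](C)(C)C(C)(C)C)[C@](O)(CO)CC[C@]2(C)O3)COC3=O | intermediate
19 | (4aS,5S,8aS)-5-{3-[(tert-butyldimethylsilyl)oxy]propyl}-8a-methyl-4a-(4-methylpent-3-en-1-yl)tetrahydro-4H-1,3-benzodioxine-2,6(5H)-dione | CC(C)=CCC[C@]2([C@H](CCCO[Si](C)(C)C(C)(C)C)C(=O)CC[C@]2(C)O3)COC3=O | intermediate
20 | prop-1-en-2-ylmagnesium bromide | C=C(C)[Mg]Br | starting material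
21 | bromomagnesium alkoxide of (4aS,5S,6R,8aS)-5-{3-[(tert-butyldimethylsilyl)oxy]propyl}-6-hydroxy-8a-methyl-4a-(4-methylpent-3-en-1-yl)-6-(prop-1-en-2-yl)hexahydro-4H-1,3-benzodioxin-2-one | CC(C)=CCC[C@]2([C@H](CCCO[Si](C)(C)C(C)(C)C)[C@@](O[Mg]Br)(C(C)=C)CC[C@]2(C)O3)COC3=O | intermediate
22 | (1R,2S,3S,4S)-2-{3-[(tert-butyldimethylsilyl)oxy]propyl}-3-(hydroxymethyl)-4-methyl-3-(4-methylpent-3-en-1-yl)-1-(prop-1-en-2-yl)cyclohexane-1,4-diol | CC(C)=CCC[C@]2([C@H](CCCO[Si](C)(C)C(C)(C)C)[C@@](O)(C(C)=C)CC[C@]2(C)O)CO | intermediate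
23 | (1R,2S,6R)-6-{3-[(tert-butyldimethylsilyl)oxy]propyl}-2-hydroxy-2-methyl-1-(4-methylpent-3-en-1-yl)-5-[(2Z)-1-oxopropan-2-ylidene]cyclohexane-1-carbaldehyde | CC(C)=CCC[C@]2([C@H](CCCO[Si](C)(C)C(C)(C)C)/C(=C(/C)C=O)CC[C@]2(C)O)C=O | intermediate
24 | (2Z)-2-[(1S,2S,5S,6S,10R)-10-{3-[(tert-butyldimethylsilyl)oxy]propyl}-1,6-dihydroxy-6-methyl-2-(prop-1-en-2-yl)spiro[4.5]decan-9-ylidene]propanal | C=C(C)[C@@H]1CC[C@]2([C@H](CCCO[Si](C)(C)C(C)(C)C)/C(=C(/C)C=O)CC[C@]2(C)O)[C@H]1O | intermediate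
25 | 2-[(1S,2S,5S,6S,10R)-10-{3-[(tert-butyldimethylsilyl)oxy]propyl}-1,6-dihydroxy-6-methyl-9-[(2Z)-1-oxopropan-2-ylidene]spiro[4.5]decan-2-yl]prop-2-enal | C=C(C=O)[C@@H]1CC[C@]2([C@H](CCCO[Si](C)(C)C(C)(C)C)/C(=C(/C)C=O)CC[C@]2(C)O)[C@H]1O | intermediate
26 | 4-(4-methylpent-3-en-1-yl)-2,5-dihydro-1,2-oxamagnesole | CC(C)=CCCC1=C[Mg]OC1 | intermediate
27 | 6-methyl-2-methylidenehept-5-en-1-ol | C=C(CO)CCC=C(C)C | intermediate
28 | 6-methyl-2-methylidenehept-5-enal | C=C(C=O)CCC=C(C)C | intermediate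
29 | triiodomethane | IC(I)I | starting material
30 | (iodomethanediyl)bis(dichlorochromium) | IC([Cr](Cl)Cl)[Cr](Cl)Cl | intermediate
31 | (1E)-1-iodo-7-methyl-3-methylideneocta-1,6-diene | C=C(/C=C/I)CCC=C(C)C | intermediate
32 | (2E,4E)-2-[(1S,2S,5S,6S,10R)-10-{3-[(tert-butyldimethylsilyl)oxy]propyl}-1,6-dihydroxy-6-methyl-9-[(2Z)-1-oxopropan-2-ylidene]spiro[4.5]decan-2-yl]-10-methyl-6-methylideneundeca-2,4,9-trienal | C=C(/C=C/C=C(/C=O)[C@@H]1CC[C@]2([C@H](CCCO[Si](C)(C)C(C)(C)C)/C(=C(/C)C=O)CC[C@]2(C)O)[C@H]1O)CCC=C(C)C | intermediate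
33 | (2Z)-2-[(1S,2S,5S,6S,10R)-10-{3-[(tert-butyldimethylsilyl)oxy]propyl}-1,6-dihydroxy-2-[(2E,4E)-1-hydroxy-10-methyl-6-methylideneundeca-2,4,9-trien-2-yl]-6-methylspiro[4.5]decan-9-ylidene]propanal | C=C(/C=C/C=C(/CO)[C@@H]1CC[C@]2([C@H](CCCO[Si](C)(C)C(C)(C)C)/C(=C(/C)C=O)CC[C@]2(C)O)[C@H]1O)CCC=C(C)C | intermediate
34 | (2E,4E)-2-[(1S,2S,5S,6S,10R)-10-{3-[(tert-butyldimethylsilyl)oxy]propyl}-1,6-dihydroxy-6-methyl-9-[(2Z)-1-oxopropan-2-ylidene]spiro[4.5]decan-2-yl]-10-methyl-6-methylideneundeca-2,4,9-trien-1-yl acetate | C=C(/C=C/C=C(/COC(C)=O)[C@@H]1CC[C@]2([C@H](CCCO[Si](C)(C)C(C)(C)C)/C(=C(/C)C=O)CC[C@]2(C)O)[C@H]1O)CCC=C(C)C | intermediate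
35 | (2E,4E)-2-[(1S,2S,5S,6S,10R)-1,6-dihydroxy-10-(3-hydroxypropyl)-6-methyl-9-[(2Z)-1-oxopropan-2-ylidene]spiro[4.5]decan-2-yl]-10-methyl-6-methylideneundeca-2,4,9-trien-1-yl acetate | C=C(/C=C/C=C(/COC(C)=O)[C@@H]1CC[C@]2([C@H](CCCO)/C(=C(/C)C=O)CC[C@]2(C)O)[C@H]1O)CCC=C(C)C | target

## Step count and risks

Total step count: 19. Longest linear sequence: 14 steps (steps 3, 4, 5, 6, 7, 8, 9, 10, 11, 12, 16, 17, 18, 19, from prop-2-yn-1-ol; the branch through steps 1 and 2 joins at step 5 and is equally long).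

Three steps most likely to fail:

**Step 7 (cation–olefin cyclisation).** The C10 cation may be intercepted by the side-chain C14=C15 olefin (5-exo closure) before the carbamate traps it, and opening at C7 or chloride capture can compete. Fallback, setting out from 3 and returning at 18: carry C12–C14 as a but-3-enyl group, whose monosubstituted olefin is a far weaker nucleophile than the prenyl olefin, and make the prenyl end afterwards by cross-metathesis. Compound 3 is carbomagnesiated with commercial but-3-enylmagnesium bromide (CuI) to the butenyl magnesium chelate F1, iodinated to the butenyl iodoalkoxide F2 and carbamoylated to the butenyl iodide F3. B-alkyl Suzuki coupling of F3 with borane 14 gives the butenyl allylic alcohol F4, Sharpless epoxidation with D-(−)-diethyl tartrate the butenyl epoxy alcohol F5, and MeAlCl2 closes the cyclohexane through the butenyl iminium salt F6 to the butenyl carbonate F7. Cross-metathesis of F7 with 2-methylbut-2-ene (second-generation Grubbs catalyst, CH2Cl2, 40 °C) then gives 18.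

**Step 10 (double oxidation with oxidative transposition).** The hindered tertiary isopropenyl carbinol may dehydrate or rearrange sluggishly, and the enal geometry is set only by the [3,3] preference. Fallback, setting out from 22 and returning at 23: Ph3SiOReO3 (5 mol%, Et2O, 0 °C) catalyses the redox-neutral 1,3-transposition of the tertiary allylic alcohol to the thermodynamically favoured primary allylic alcohol F8 (tetrasubstituted olefin). TEMPO (cat.) and PhI(OAc)2 then oxidise both primary alcohols of F8, the allylic one to the enal and the neopentyl one to the C26 aldehyde, giving 23.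

**Step 11 (carbonyl-ene spirocyclisation).** A concerted ene pathway could give the cis (14-epi) cyclopentanol, and chloride capture or methyl transfer from Me2AlCl can intervene. Fallback, setting out from 23 and returning at 24: SeO2 (cat.) and t-BuOOH hydroxylate the (E)-methyl of the prenyl group to the allylic alcohol F9. NBS/Me2S (Corey–Kim bromination, CH2Cl2, −20 °C) converts it into the allylic bromide F10; these conditions leave the two aldehydes alone. CrCl2 (THF, 0 °C) then generates the allylchromium species F11, which adds through its γ-carbon C14 to the C26 aldehyde in a chair Zimmerman–Traxler transition state (intramolecular Nozaki–Hiyama allylation, trans product expected), giving 24 with the isopropenyl group formed by allyl transposition.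

Further compounds
F1 | step 7 | 4-(but-3-en-1-yl)-3-methyl-2,5-dihydro-1,2-oxamagnesole | CC1=C(CCC=C)CO[Mg]1
F2 | step 7 | iodomagnesium (2Z)-2-(but-3-en-1-yl)-3-iodobut-2-en-1-olate | I[Mg]OC/C(CCC=C)=C(/C)I
F3 | step 7 | (2Z)-2-(but-3-en-1-yl)-3-iodobut-2-en-1-yl dimethylcarbamate | CN(C)C(=O)OC/C(CCC=C)=C(/C)I
F4 | step 7 | (2Z,6Z)-2-(but-3-en-1-yl)-10-[(tert-butyldimethylsilyl)oxy]-6-(hydroxymethyl)-3-methyldeca-2,6-dien-1-yl dimethylcarbamate | OC/C(CC/C(C)=C(\COC(=O)N(C)C)CCC=C)=C\CCCO[Si](C)(C)C(C)(C)C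
F5 | step 7 | (2Z)-2-(but-3-en-1-yl)-5-[(2R,3S)-3-{3-[(tert-butyldimethylsilyl)oxy]propyl}-2-(hydroxymethyl)oxiran-2-yl]-3-methylpent-2-en-1-yl dimethylcarbamate | OC[C@@]1(CC/C(C)=C(\COC(=O)N(C)C)CCC=C)O[C@H]1CCCO[Si](C)(C)C(C)(C)C
F6 | step 7 | N-[(4aS,5S,6S,8aS)-4a-(but-3-en-1-yl)-5-{3-[(tert-butyldimethylsilyl)oxy]propyl}-6-hydroxy-6-(hydroxymethyl)-8a-methylhexahydro-4H-1,3-benzodioxin-2-ylidene]-N-methylmethanaminium chloride | C=CCC[C@]2([C@H](CCCO[Si](C)(C)C(C)(C)C)[C@](O)(CO)CC[C@]2(C)O3)COC3=[N+](C)C.[Cl-]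
F7 | step 7 | (4aS,5S,6S,8aS)-4a-(but-3-en-1-yl)-5-{3-[(tert-butyldimethylsilyl)oxy]propyl}-6-hydroxy-6-(hydroxymethyl)-8a-methylhexahydro-4H-1,3-benzodioxin-2-one | C=CCC[C@]2([C@H](CCCO[Si](C)(C)C(C)(C)C)[C@](O)(CO)CC[C@]2(C)O3)COC3=O
F8 | step 10 | (1S,2S,3R)-3-{3-[(tert-butyldimethylsilyl)oxy]propyl}-2-(hydroxymethyl)-4-[(2Z)-1-hydroxypropan-2-ylidene]-1-methyl-2-(4-methylpent-3-en-1-yl)cyclohexan-1-ol | CC(C)=CCC[C@]2([C@H](CCCO[Si](C)(C)C(C)(C)C)/C(=C(/C)CO)CC[C@]2(C)O)CO
F9 | step 11 | (1R,2S,6R)-6-{3-[(tert-butyldimethylsilyl)oxy]propyl}-2-hydroxy-1-[(3E)-5-hydroxy-4-methylpent-3-en-1-yl]-2-methyl-5-[(2Z)-1-oxopropan-2-ylidene]cyclohexane-1-carbaldehyde | OC/C(C)=C/CC[C@]2([C@H](CCCO[Si](C)(C)C(C)(C)C)/C(=C(/C)C=O)CC[C@]2(C)O)C=O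
F10 | step 11 | (1R,2S,6R)-1-[(3E)-5-bromo-4-methylpent-3-en-1-yl]-6-{3-[(tert-butyldimethylsilyl)oxy]propyl}-2-hydroxy-2-methyl-5-[(2Z)-1-oxopropan-2-ylidene]cyclohexane-1-carbaldehyde | BrC/C(C)=C/CC[C@]2([C@H](CCCO[Si](C)(C)C(C)(C)C)/C(=C(/C)C=O)CC[C@]2(C)O)C=O
F11 | step 11 | allylchromium dichloride derived from F10 (chromium on the former bromomethyl carbon) | Cl[Cr](Cl)C/C(C)=C/CC[C@]2([C@H](CCCO[Si](C)(C)C(C)(C)C)/C(=C(/C)C=O)CC[C@]2(C)O)C=O
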